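The readings come from a simulation on assumed constants, noise included.

In a one-step world free monomer passes into chains and stays there, so the curve climbs up to its last time. The dawn flask, which is the flask asked about, does otherwise: its chains read 28.8% at 0.833 d but 4.3% at 5.00 d.

common to all: free monomer 0.10 M

| run | initiator | remark | time |
|---|---|---|---|
| dawn | 0.20 mM | the very flask that is asked about, followed so far |  |
| noon | 0.30 mM | run made earlier |  |
| flask | 0.20 mM |  | 15 d |

- dawn (time / d: monomer in chains / %): 0.167: 17.6; 0.250: 21.8; 0.500: 28.3; 0.833: 28.8; 1.67: 21.1; 2.50: 14.7; 5.00: 4.3
- noon (time / d: monomer in chains / %): 0.167: 20.9; 0.333: 29.4; 0.625: 33.1; 1.25: 29.0; 2.50: 15.6; 5.00: 4.5; 10.0: 0.3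

(readings scatter by 0.3 percentage points)

- when, up to 15 d, the flask holds most monomer in chains
- the amount of monomer in chains, in percent of the free monomer charged, at that time



Add a second step, in which chains are lost in proportion to their amount. The late readings then give the quantity we carry, the tail constant, which is the first-order fraction of the chains lost per day once making has faded. The dawn readings at 2.50 d and 5.00 d give 0.492 d⁻¹, and the noon run over the same window gives 0.497 d⁻¹, so within the scatter these two initiator charges share one tail.

Now add the rest: we take it that making fades as free monomer goes, so that the maximum is the crossing where making falls to the level of loss and the net slope changes sign. In the dawn flask the slope is 0.0150 d⁻¹ of the charge between 0.500 d and 0.833 d, then −0.0920 d⁻¹ up to 1.67 d. A straight line between the midpoints of those intervals crosses zero at 0.749 d, which is our own reckoning, with a top just above the 28.8% read at 0.833 d.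

The forecast gives 0.69 d and 29.2%, earlier than our crossing: “The curve therefore flattens at about 0.7 d.”

The flask peaks at 0.666 d with 29.0%, and at 0.324 d its chains are made 1.67 times faster than they are used up.

    initiator → 2 initiating radical (k = 5.40 × 10⁻⁴ min⁻¹)
    free monomer + initiating radical → growing radical + monomer in chains (k = 5.20 × 10⁵ M⁻¹ min⁻¹)
    free monomer + growing radical → monomer in chains + growing radical, rate k3*[growing radical]*[free monomer] (k = 25000 M⁻¹ min⁻¹)
    2 growing radical → dead chain (k = 1.00 × 10⁶ M⁻¹ s⁻¹)
    monomer in chains → over-reaction product (k = 3.60 × 10⁻⁴ min⁻¹)
    free monomer + monomer in chains → side product (k = 0.0160 M⁻¹ min⁻¹)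

At 7.50 d, half of the longest time allowed, the flask holds 1.21% in chains. The tail constant carries that amount to 0.0304% at the longest time allowed, when the flask holds 0.0295%. In the neighbour charged with 8.0 × 10⁻⁴ M of initiator, the same constant needs 14.9 d to bring its best of 44.6% down to 0.0290%, the amount that neighbour holds at 15.0 d.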